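I started from a small charge: Friday's flask held one equivalent of reagent, and I wanted to know where that reagent went before judging the richer flasks.

| flask | substrate | reagent | temperature | remark | time |
|---|---|---|---|---|---|
| Friday's | 1.5 M | 1.5 M | 125 °C | run made earlier |  |
| amber | 1.0 M | 1.50 M | 125 °C |  | 3.0 h |
| grey | 1.0 M | 1.50 M | 100 °C |  | 3.0 h |
| violet | 1.0 M | 1.50 M |  | at 75 °C until 50 min, from then on at 125 °C | 3.0 h |
| ochre | 1.0 M | 1.50 M | 75 °C |  | 3.0 h |

Friday's run (percent of the substrate charged)

| time / min | single product / % | substrate / % |
|---|---|---|
| 3.00 | 11 | 91 |
| 5.00 | 13 | 88 |
| 8.00 | 15 | 80 |
| 12.0 | 19 | 74 |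
| 20.0 | 23 | 64 |
| 40.0 | 26 | 47 |

(standard deviation of a reading: 1.5 percentage points)

- the earlier runs do not show what temperature does; that part of a forecast is a guess

- which flask leads in amount of single product, in percent of the substrate charged ("all alike" within 1.5 percentage points) (amber / grey / violet / ochre / all alike)
- how much single product is there at the end, in percent of the substrate charged: amber
- how much single product is there at the end, in percent of the substrate charged: grey
- how much single product is there at the end, in percent of the substrate charged: violet
- how much single product is there at the end, in percent of the substrate charged: ochre

I kept a ledger of the reagent, supposing that each mole of substrate consumed cost one mole of reagent, and that each consumed mole no longer found as single product had cost a second mole. Because Friday's two charges were equal, its last reading, at 40.0 min, closes in percent of the reagent charge: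

| Entry | Share of the reagent |
|---|---|
| Spent on consuming substrate | 53.0% |
| Spent on reacting single product onward | 27.0% |
| Unspent | 20.0% |

This gives 1.51 for the reagent price, the moles of reagent spent per mole of substrate consumed. Reckoned over a short interval, the price starts at one and reaches two at the crossing, where single product is used as fast as it is made and stops growing. Over Friday's last interval, from 20.0 min to 40.0 min, the price read 1.82, a rough reading given the scatter of 1.5 percentage points, but near that crossing.

At a price of two, amber's 1.50 M of reagent covers 75.0% of its substrate, so I treated the reagent as the limiting reagent of this ledger. Amber runs much longer than Friday's readings, so I held its single product near Friday's 26%. Reagent spent is two moles per mole consumed, less one per mole of single product standing, so, counting amber's reagent as fully spent, I reckoned its books to close at conversion 88.0% and price 1.70. That a cooler flask reaches the crossing later, and so might lead, was a guess.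

The forecast named grey as leader at 24.5%, with amber 17%, which is below my figure, violet 18% and ochre 15%, on the ground that “Single product peaks and then fades”.

The flasks gave amber 28.6%, grey 33.6%, violet 25.8% and ochre 23.7%, so grey led.

    substrate + reagent → single product + by-product (k = 9.94 × 10⁻⁵ M⁻¹ s⁻¹, Ea = 68.0 kJ mol⁻¹)
    reagent + single product ⇌ double product + by-product (K = 5.05, k = 1.22 × 10⁻⁴ M⁻¹ s⁻¹, Ea = 99.0 kJ mol⁻¹, ΔH = −25.0 kJ mol⁻¹)
    crystals ⇌ by-product, rate k3*(cs3 - [by-product]) while solid is left; crystals form when [by-product] > cs3 (solubility = 0.230 M, k = 0.0111 s⁻¹)
    (constants at 100 °C)

Grey ended at a price of 1.47, and over its second half the price was 1.87, close to the crossing. The neighbouring flask was grey with 0.60 M of reagent. It kept 67% of its substrate and held 25.6% single product and 6.97% double product, so its price was 1.21. On the 0.325 M of substrate consumed, that price comes to 0.395 M of reagent, and the neighbouring flask spent 0.395 M.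

The runs were generated by integration for an exercise.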